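**Retrosynthetic overview**
- The target is robinetinidol-(4α→6)-epigallocatechin: a 5-deoxy upper unit (2R,3S,4S, all-trans) joined through C4 to C6 of a (2R,3R)-epigallocatechin lower unit.
- Last disconnection: global deprotection (upper-unit acetates by methanolysis; lower-unit benzyl ethers and a C8 bromine cap by hydrogenolysis).
- Key disconnection: the C4(ring C)–C6(ring D) bond, from a per-O-acetylated ("disarmed") flavan-3,4-diol C4 donor and a C8-bromo-capped, per-O-benzylated ("armed") epigallocatechin. This is the proposed new step and it sets C4.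
- Donor from (+)-dihydrorobinetin (ketone reduction, peracetylation); acceptor from (−)-epigallocatechin (benzylation, C8 bromination).
- No ring is built: rings A–C come intact from dihydrorobinetin and rings D–F from epigallocatechin; the order of events is C4 activation, C8 capping, C4–C6 coupling, deprotection.

Assumption: (+)-dihydrorobinetin and (−)-epigallocatechin are bought as the natural single enantiomers; C2/C3 of both units are taken from them.

**Step 1**
Reactants: 1 (+)-dihydrorobinetin
Product: 2 (+)-leucorobinetinidin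
Conditions: NaBH4, EtOH, 0 °C → rt, argon
Reagents that add atoms: none
Why: Borohydride reduction of the aryl ketone, in which axial hydride delivery to C4 of the 2,3-trans-dihydroflavonol gives mainly the equatorial 3,4-trans (4R) alcohol as established for this compound class; C2 and C3 are untouched and the C4 configuration is not critical because this centre is ionised in step 5.

**Step 2**
Reactants: 2 (+)-leucorobinetinidin; 3 acetic anhydride
Product: 4 hexa-O-acetyl-leucorobinetinidin
Conditions: Ac2O, pyridine, DMAP (cat.), 0 °C → rt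
Reagents that add atoms: acetic anhydride, CC(=O)OC(C)=O
Why: Exhaustive O-acetylation (DMAP-catalysed esterification) of the four phenols and both secondary alcohols touches no stereocentre and installs at once the C4 leaving group, the participating 3-acetoxy group and electron-poor rings A and B.

**Step 3**
Reactants: 5 (−)-epigallocatechin; 6 benzyl bromide
Product: 7 5,7,3',4',5'-penta-O-benzyl-(−)-epigallocatechin
Conditions: BnBr (5.5 equiv), K2CO3, DMF, 0 °C → rt, argon
Reagents that add atoms: benzyl bromide, BrCc1ccccc1
Why: Williamson ether synthesis in which the five phenoxides are alkylated far faster than the secondary 3-OH, and low temperature under argon limits C-benzylation, pyrogallol autoxidation and C2 epimerisation, so both stereocentres of 5 are kept.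

**Step 4**
Reactants: 7 5,7,3',4',5'-penta-O-benzyl-(−)-epigallocatechin; 8 N-bromosuccinimide
Product: 9 8-bromo-5,7,3',4',5'-penta-O-benzyl-(−)-epigallocatechin
Conditions: NBS (1.0 equiv), CH2Cl2, −78 → 0 °C
Reagents that add atoms: N-bromosuccinimide, O=C1CCC(=O)N1Br
Why: Electrophilic aromatic bromination of the most electron-rich arene (ring D) occurs at C8 and not at C6, which is flanked by two benzyloxy groups, as known for per-O-benzyl flavan-3-ols; this installs the removable C8 cap and touches no stereocentre.

**Step 5**
Reactants: 4 hexa-O-acetyl-leucorobinetinidin; 9 8-bromo-5,7,3',4',5'-penta-O-benzyl-(−)-epigallocatechin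
Product: 11 3,7,3',4',5'-penta-O-acetyl-robinetinidol-(4α→6)-[8-bromo-5,7,3',4',5'-penta-O-benzyl-epigallocatechin], via dioxolanium triflate 10 (not isolated)
Conditions: 9 (2.5 equiv, excess recovered), TMSOTf (0.3 equiv), 4 Å MS, CH2Cl2, −20 → 0 °C
Reagents that add atoms: none
Why: Proposed new method: an acyl-disarmed, halogen-capped Friedel–Crafts interflavan coupling, in which per-O-acetylation makes rings A and B of the 5-deoxy donor 4 too electron-poor to self-alkylate (the usual fate of resorcinol-type flavan-4-yl cations) while the C4 acetate can still ionise through donation from the ring oxygen O1 and anchimeric assistance by the 3-acetoxy group, giving the cis-fused β-face dioxolanium ion 10; the benzyl-armed ring D of 9, with C8 blocked by bromine, then attacks C4 through its only free position C6 from the α face with inversion, forming the C4–C6 bond and setting the 4S (3,4-trans, 4α) centre; the closest known chemistry is the Lewis-acid-promoted coupling of per-O-benzyl catechin-type (5,7-dioxygenated) C4 electrophiles with 3-O-acyl participation and C8 halogen capping, together with the armed/disarmed logic of glycosylation, neither of which has been shown for a 5-deoxy peracetylated donor or a gallo-type capped acceptor.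

**Step 6**
Reactants: 11 3,7,3',4',5'-penta-O-acetyl-robinetinidol-(4α→6)-[8-bromo-5,7,3',4',5'-penta-O-benzyl-epigallocatechin]
Product: 12 robinetinidol-(4α→6)-[8-bromo-5,7,3',4',5'-penta-O-benzyl-epigallocatechin]
Conditions: K2CO3 (0.3 equiv), degassed MeOH/THF, argon, 0 °C → rt; then AcOH to pH 5
Reagents that add atoms: none
Why: Base-catalysed transesterification (Zemplén-type methanolysis) removes the four aryl acetates and the secondary 3-acetate as methyl acetate, while benzyl ethers, the aryl bromide and all five stereocentres are inert to catalytic carbonate in methanol at or below room temperature under argon.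

**Step 7**
Reactants: 12 robinetinidol-(4α→6)-[8-bromo-5,7,3',4',5'-penta-O-benzyl-epigallocatechin]
Product: 13 robinetinidol-(4α→6)-epigallocatechin (CNP0311915.2)
Conditions: H2 (1 atm), Pd(OH)2/C, Et3N (1.5 equiv), THF/MeOH/H2O, rt; filter, acidify with dilute HCO2H, lyophilise
Reagents that add atoms: none
Why: Heterogeneous catalytic hydrogenolysis cleaves the five benzyl ethers and, in the same operation, the aryl C–Br bond (hydrodehalogenation, HBr taken up by Et3N); the C2–O1 and C4–C6 bonds of flavans survive these conditions, so the five stereocentres are delivered unchanged.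

**Compound list**

1 | (+)-dihydrorobinetin, (2R,3R)-3,7-dihydroxy-2-(3,4,5-trihydroxyphenyl)chroman-4-one | Oc1ccc2c(c1)O[C@H](c1cc(O)c(O)c(O)c1)[C@@H](O)C2=O | starting material
2 | (+)-leucorobinetinidin, (2R,3S,4R)-2-(3,4,5-trihydroxyphenyl)chromane-3,4,7-triol (2,3-trans-3,4-trans) | Oc1ccc2c(c1)O[C@H](c1cc(O)c(O)c(O)c1)[C@@H](O)[C@@H]2O | intermediate
3 | acetic anhydride | CC(=O)OC(C)=O | starting material
4 | hexa-O-acetyl-leucorobinetinidin, the 3,4,7,3',4',5'-hexaacetate of 2 with its configuration retained (2-aryl α, 3-OAc β, 4-OAc α) | CC(=O)Oc1ccc2c(c1)O[C@H](c1cc(OC(C)=O)c(OC(C)=O)c(OC(C)=O)c1)[C@@H](OC(C)=O)[C@@H]2OC(C)=O | intermediate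
5 | (−)-epigallocatechin, (2R,3R)-2-(3,4,5-trihydroxyphenyl)chromane-3,5,7-triol (2,3-cis) | Oc1cc(O)c2c(c1)O[C@H](c1cc(O)c(O)c(O)c1)[C@H](O)C2 | starting material
6 | benzyl bromide | BrCc1ccccc1 | starting material
7 | 5,7,3',4',5'-penta-O-benzyl-(−)-epigallocatechin, (2R,3R)-5,7-bis(benzyloxy)-2-[3,4,5-tris(benzyloxy)phenyl]chroman-3-ol | c1ccccc1COc1cc(OCc3ccccc3)c2c(c1)O[C@H](c1cc(OCc3ccccc3)c(OCc3ccccc3)c(OCc3ccccc3)c1)[C@H](O)C2 | intermediate
8 | N-bromosuccinimide | O=C1CCC(=O)N1Br | starting material
9 | 8-bromo-5,7,3',4',5'-penta-O-benzyl-(−)-epigallocatechin, (2R,3R), bromine on ring D between the 7-benzyloxy carbon and C8a | c1ccccc1COc1cc(OCc3ccccc3)c2c(c1Br)O[C@H](c1cc(OCc3ccccc3)c(OCc3ccccc3)c(OCc3ccccc3)c1)[C@H](O)C2 | intermediate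
10 | dioxolanium triflate: 2-methyl-1,3-dioxolan-2-ylium ion cis-fused across O3–C3–C4–O4 on the β face of the 7,3',4',5'-tetra-O-acetyl upper unit (2-aryl α), triflate counter-ion | CC(=O)Oc1ccc2c(c1)O[C@H](c1cc(OC(C)=O)c(OC(C)=O)c(OC(C)=O)c1)[C@@H](O4)[C@H]2[O+]=C4C.[O-]S(=O)(=O)C(F)(F)F | intermediate
11 | 3,7,3',4',5'-penta-O-acetyl-robinetinidol-(4α→6)-[8-bromo-5,7,3',4',5'-penta-O-benzyl-epigallocatechin]; upper unit 2R,3S,4S (all-trans), lower unit 2R,3R | CC(=O)Oc1ccc2c(c1)O[C@H](c1cc(OC(C)=O)c(OC(C)=O)c(OC(C)=O)c1)[C@@H](OC(C)=O)[C@@H]2c1c(OCc3ccccc3)c(Br)c2c(c1OCc3ccccc3)C[C@@H](O)[C@@H](c1cc(OCc3ccccc3)c(OCc3ccccc3)c(OCc3ccccc3)c1)O2 | intermediate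
12 | robinetinidol-(4α→6)-[8-bromo-5,7,3',4',5'-penta-O-benzyl-epigallocatechin]; upper unit 2R,3S,4S with free OH groups, lower unit 2R,3R | Oc1ccc2c(c1)O[C@H](c1cc(O)c(O)c(O)c1)[C@@H](O)[C@@H]2c1c(OCc3ccccc3)c(Br)c2c(c1OCc3ccccc3)C[C@@H](O)[C@@H](c1cc(OCc3ccccc3)c(OCc3ccccc3)c(OCc3ccccc3)c1)O2 | intermediate
13 | robinetinidol-(4α→6)-epigallocatechin (CNP0311915.2); upper unit 2R,3S,4S, lower unit 2R,3R | Oc1ccc2c(c1)O[C@H](c1cc(O)c(O)c(O)c1)[C@@H](O)[C@@H]2c1c(O)cc2c(c1O)C[C@@H](O)[C@@H](c1cc(O)c(O)c(O)c1)O2 | target

**Step count and risks**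

Total step count: 7. Longest linear sequence: 5 steps (steps 1, 2, 5, 6, 7 from 1; the branch from 5 through steps 3, 4, 5, 6, 7 is equally long).

The three steps most likely to fail:

Step 5, the proposed new coupling. The disarmed donor may ionise sluggishly, the cation may lose H-3 to an enol acetate, or the tribenzyloxyphenyl ring E of 9 may compete with the hindered C6. The fallback is the known biomimetic flavan-3,4-diol/flavan-3-ol condensation. It sets out from 2, which is stirred with an excess of unprotected 5 in 0.1 M aqueous HCl at room temperature under argon. The free phloroglucinol-type ring D of 5 captures the C4 carbocation of 2 far faster than any other ring, and the main products are 13 and its regioisomer robinetinidol-(4α→8)-epigallocatechin F1. These are separated on Sephadex LH-20 and by reversed-phase HPLC, so the route is rejoined directly at 13, with lower regioselectivity but no protecting groups.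

Step 3, perbenzylation of free epigallocatechin. The pyrogallol ring is oxidised easily as its phenoxide, and C-benzylation or C2 epimerisation can lower the yield. The fallback sets out from 5 and never exposes the free polyphenolate. Acetic anhydride 3 in pyridine gives air-stable (−)-epigallocatechin hexaacetate F2. NaH, benzyl bromide 6 and a controlled amount of water in DMF at 0 °C then cleave the aryl acetates one at a time and benzylate each phenoxide as it is released, giving 3-O-acetyl-5,7,3',4',5'-penta-O-benzyl-(−)-epigallocatechin F3. K2CO3 in MeOH/THF removes the remaining alkyl acetate and returns to 7.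

Step 6, basic deacetylation. The hindered secondary 3-acetate is slow, and the liberated upper-unit pyrogallol phenoxide can autoxidise or open ring C through a ring B quinone methide (C2 epimerisation). The fallback sets out from 11 and inverts the order of the deprotections so that no phenoxide is formed. Hydrogenolysis (H2, Pd(OH)2/C, THF/EtOAc, rt) first removes the benzyl ethers and the bromine, giving robinetinidol-(4α→6)-epigallocatechin 3,7,3',4',5'-pentaacetate F4. Acid-catalysed methanolysis (1.25 M HCl in MeOH, rt → 40 °C, argon) then gives 13 directly; the 5-deoxy interflavan bond is expected to tolerate these conditions.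

**Further compounds**

F1 | step 5 | robinetinidol-(4α→8)-epigallocatechin (regioisomer of 13; upper unit 2R,3S,4S, lower unit 2R,3R) | Oc1ccc2c(c1)O[C@H](c1cc(O)c(O)c(O)c1)[C@@H](O)[C@@H]2c1c(O)cc(O)c2c1O[C@H](c1cc(O)c(O)c(O)c1)[C@H](O)C2
F2 | step 3 | (−)-epigallocatechin hexaacetate (3,5,7,3',4',5'-hexa-O-acetyl, 2R,3R) | CC(=O)Oc1cc(OC(C)=O)c2c(c1)O[C@H](c1cc(OC(C)=O)c(OC(C)=O)c(OC(C)=O)c1)[C@H](OC(C)=O)C2
F3 | step 3 | 3-O-acetyl-5,7,3',4',5'-penta-O-benzyl-(−)-epigallocatechin (2R,3R) | c1ccccc1COc1cc(OCc3ccccc3)c2c(c1)O[C@H](c1cc(OCc3ccccc3)c(OCc3ccccc3)c(OCc3ccccc3)c1)[C@H](OC(C)=O)C2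
F4 | step 6 | robinetinidol-(4α→6)-epigallocatechin 3,7,3',4',5'-pentaacetate (acetates on the upper unit only; upper unit 2R,3S,4S, lower unit 2R,3R) | CC(=O)Oc1ccc2c(c1)O[C@H](c1cc(OC(C)=O)c(OC(C)=O)c(OC(C)=O)c1)[C@@H](OC(C)=O)[C@@H]2c1c(O)cc2c(c1O)C[C@@H](O)[C@@H](c1cc(O)c(O)c(O)c1)O2
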